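## Structural features

The target is a C–C-linked biflavone without stereocentres. Unit 1 (benzo ring A, pyranone ring C, aryl ring B) is 5-hydroxy-7-methoxy-2-(4-hydroxyphenyl)chromen-4-one; unit 2 (benzo ring D, pyranone ring F, aryl ring E) is 5,7-dihydroxy-2-(4-methoxyphenyl)chromen-4-one. The units share one bond, from C3 of ring C to C3' of ring E (ortho to the ring E methoxy group). Ring C is therefore fully substituted: ring B on C2, ring E on C3, and the C4 carbonyl peri to the C5 oxygen of ring A. Of the six phenolic oxygens four are free (two chelated to the C4 carbonyls) and two are methyl ethers (C7 of ring A, C4' of ring E) that must survive while the others are unmasked. Fragile points are the pyranone rings (opening by hydroxide or alkoxide at C2), the electron-rich rings A and D (C6 and C8 open to electrophiles and oxidants) and the free phenols. The real difficulty is ring C: the C3–aryl bond at a crowded, fully substituted carbon, the placement of two different aryl groups on C2 and C3, and the C4 carbonyl carbon, which lies between two ortho oxygens of ring A and is poorly reached by nucleophiles. The key step exploits this last feature: the oxygen that becomes O1 is a free phenol ortho to the formyl carbon that becomes C4, so C4–H can be metalated by chelation and joined to a carbene carbon (future C3) that already carries ring E, next to a ketone carbon (future C2) that carries ring B.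

## Logic of the disconnections

14 is traced back to 12 by cutting three O–benzyl bonds (C5 and C7 of ring D, C4' of ring B) and the O–CH3 bond at C5 of ring A. This keeps every phenol masked as an ether through the base, palladium and rhodium chemistry, and lets ring A enter as a commercial aldehyde. The forward step must remove the benzyl groups and only the methyl ether peri to C4=O of ring C, passing through 13, while the methyl ethers at C7 of ring A and C4' of ring E stay.

12 is cut in ring C at C3–C4 and at O1–C2, which leads through 11 to 9 and 10. The cut is made there because the C4 carbon is then approached through its own C–H bond, directed by the phenol that becomes O1, and not by nucleophilic attack on a di-ortho-substituted acyl group. The gain is large: the whole of ring C and the placement of rings B and E fall back to a commercial aldehyde and one open-chain diazo ketone. The forward step must couple an acyl–metal bond with a hindered carbene carbon faster than the carbene decays, and the phenol must then close on the only ketone within reach.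

9 is cut at the C=N2 bond and gives 8. The diazo group is the activating device of the key step and adds no carbon. The forward step needs the CH2 group of 8 to be acidic enough for diazo transfer under a base that leaves ring F intact.

8 is cut between C3' of ring E and the CH2 carbon, giving 6 and 7. This bond becomes the C3–C3' bond of the target; it is made here at an unhindered primary enolate carbon, long before ring C exists. The forward step must stop at mono-arylation and tolerate the flavone of unit 2.

6 is cut in ring F at O1–C2, with the C2=C3 unsaturation taken back through 5 to the open enone 4, and 4 is cut at its Cα=Cβ bond to 2 and 3. This is the standard chalcone logic for a flavone with an unsubstituted C3 and brings the bromine on ring E in from a commercial aldehyde. The forward steps need a base-stable protection of the ring D oxygens and an oxidant that spares the aryl bromide.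

2 is cut at two O–benzyl bonds to 1. The forward step must leave the carbonyl-chelated hydroxyl free, because it becomes O1 of ring F.

## Other disconnections considered

Alternative 1: the first cut that comes to mind is the inter-unit bond C3–C3' between two finished flavones. 2-[4-(Benzyloxy)phenyl]-3-iodo-5,7-dimethoxy-4H-chromen-4-one A1 and the boronate 5,7-bis(benzyloxy)-2-[4-methoxy-3-(4,4,5,5-tetramethyl-1,3,2-dioxaborolan-2-yl)phenyl]-4H-chromen-4-one A2 would be joined by Suzuki–Miyaura coupling to 12. The coupling would have to form a bond with three ortho substituents at C3 of a chromone whose C4 carbonyl is crowded by the C5 methoxy group. Transmetalation to such a centre is expected to be slow, and the two escape processes (protodeiodination of the electron-rich iodide, protodeboronation of the ortho-methoxy boronate) both end in monomeric flavones. It also needs two separately functionalised flavones, eight steps against seven, and it builds ring C before the hard bond. The chosen plan makes that bond at a CH2 stage.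

Alternative 2: the same two bonds of ring C (C3–C4 and O1–C2) can be cut with an alkyne as the C2–C3 unit. Oxidative annulation of 10 with the diarylalkyne 5,7-bis(benzyloxy)-2-(3-{[4-(benzyloxy)phenyl]ethynyl}-4-methoxyphenyl)-4H-chromen-4-one A3 (from 6 by Sonogashira coupling), with [Cp*RhCl2]2 and Cu(OAc)2 as oxidant, would give 12 in one step less. The insertion of an unsymmetrical diarylalkyne into the acyl–rhodium bond decides which aryl ends on C2. The alkyne carbon that binds rhodium (future C2) is expected to take the bulkier and potentially chelating aryl group, here ring E with its ortho methoxy group, and the electronic difference between the two oxygenated aryl groups is small. The likely main product would be the regioisomer 3-[4-(benzyloxy)phenyl]-2-{5-[5,7-bis(benzyloxy)-4-oxo-4H-chromen-2-yl]-2-methoxyphenyl}-5,7-dimethoxy-4H-chromen-4-one A4. Diazo ketone 9 is the regiodefined equivalent of A3 and costs one step.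

Alternative 3: the same bonds can be cut in the ionic sense. C-acylation of the enolate of 8 with 2,4,6-trimethoxybenzoyl chloride would give 1-[4-(benzyloxy)phenyl]-2-{5-[5,7-bis(benzyloxy)-4-oxo-4H-chromen-2-yl]-2-methoxyphenyl}-3-(2,4,6-trimethoxyphenyl)propane-1,3-dione A5, followed by chelation-controlled demethylation and cyclodehydration. This is one step shorter on paper, but it rests on nucleophilic attack at the most hindered carbonyl carbon of the molecule by a hindered, ambident enolate, so O-acylation and slow C–C bond formation are the expected course. The free 2-aryl-1,3-diketone would also be open to retro-Claisen cleavage during demethylation. The chosen plan replaces that attack by a chelation-assisted C–H metalation; Alternative 3 is kept as a fallback.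

Key step: step 6

Remark on the chemistry: the SMILES gives no descriptor for the hindered C3–C3' axis, so no axial configuration is set; 5 and 11 are racemic intermediates whose stereocentres disappear.

## Route

Step 1
Reactants: 1 1-(2,4,6-trihydroxyphenyl)ethan-1-one
Product: 2 1-[2,4-bis(benzyloxy)-6-hydroxyphenyl]ethan-1-one
Conditions: BnBr (2.1 equiv), K2CO3 (2.2 equiv), acetone, reflux
Reagents that add atoms: benzyl bromide, BrCc1ccccc1
Why: Williamson etherification: the hydroxyl that stays hydrogen-bonded to the acetyl carbonyl is the least acidic and least nucleophilic, so two equivalents of benzyl bromide should alkylate the para hydroxyl and one ortho hydroxyl and stop there.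

Step 2
Reactants: 2 1-[2,4-bis(benzyloxy)-6-hydroxyphenyl]ethan-1-one, 3 3-bromo-4-methoxybenzaldehyde
Product: 4 (E)-1-[2,4-bis(benzyloxy)-6-hydroxyphenyl]-3-(3-bromo-4-methoxyphenyl)prop-2-en-1-one
Conditions: KOH (aq. 50%), EtOH/THF, rt
Reagents that add atoms: none
Why: Claisen–Schmidt condensation: the methyl ketone enolate adds to the non-enolisable aldehyde 3 and E1cB loss of water gives the conjugated E-enone under thermodynamic control; benzyl ethers and the aryl bromide are inert to KOH.

Step 3
Reactants: 4 (E)-1-[2,4-bis(benzyloxy)-6-hydroxyphenyl]-3-(3-bromo-4-methoxyphenyl)prop-2-en-1-one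
Product: 6 5,7-bis(benzyloxy)-2-(3-bromo-4-methoxyphenyl)-4H-chromen-4-one, via flavanone 5 (not isolated)
Conditions: I2 (10 mol%), DMSO, 120 °C
Reagents that add atoms: none
Why: Iodine/DMSO oxidative cyclisation of a 2'-hydroxychalcone: 6-endo oxa-Michael closure of ring F gives flavanone 5, α-iodination and loss of HI introduce the C2=C3 double bond, and DMSO reoxidises HI to I2; the aryl bromide and the benzyl ethers should survive.

Step 4
Reactants: 6 5,7-bis(benzyloxy)-2-(3-bromo-4-methoxyphenyl)-4H-chromen-4-one, 7 1-[4-(benzyloxy)phenyl]ethan-1-one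
Product: 8 1-[4-(benzyloxy)phenyl]-2-{5-[5,7-bis(benzyloxy)-4-oxo-4H-chromen-2-yl]-2-methoxyphenyl}ethan-1-one
Conditions: Pd2(dba)3 (2 mol%), Xantphos (5 mol%), K3PO4 (2.5 equiv), toluene, 90 °C
Reagents that add atoms: none
Why: Palladium-catalysed ketone α-arylation: zerovalent palladium inserts into the C–Br bond of 6, the potassium enolate of 7 displaces bromide on palladium and reductive elimination forms the aryl–CH2 bond (the future C3–C3' bond) at an unhindered primary carbon. The ortho methoxy group should block a second arylation of the more acidic product, and K3PO4 is too weak a nucleophile to open ring F.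

Step 5
Reactants: 8 1-[4-(benzyloxy)phenyl]-2-{5-[5,7-bis(benzyloxy)-4-oxo-4H-chromen-2-yl]-2-methoxyphenyl}ethan-1-one
Product: 9 1-[4-(benzyloxy)phenyl]-2-{5-[5,7-bis(benzyloxy)-4-oxo-4H-chromen-2-yl]-2-methoxyphenyl}-2-diazoethan-1-one
Conditions: 4-acetamidobenzenesulfonyl azide (1.3 equiv), DBU (1.5 equiv), MeCN, 0 °C to rt
Reagents that add atoms: 4-acetamidobenzenesulfonyl azide, CC(=O)Nc1ccc(cc1)S(=O)(=O)N=[N+]=[N-]
Why: Regitz diazo transfer: DBU deprotonates the doubly activated benzylic CH2 group of 8, the enolate attacks the terminal nitrogen of the sulfonyl azide and the triazene adduct collapses to the diazo ketone and the sulfonamide; the donor/acceptor diazo ketone should be stable enough to be purified quickly and kept cold.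

Step 6
Reactants: 9 1-[4-(benzyloxy)phenyl]-2-{5-[5,7-bis(benzyloxy)-4-oxo-4H-chromen-2-yl]-2-methoxyphenyl}-2-diazoethan-1-one, 10 2-hydroxy-4,6-dimethoxybenzaldehyde
Product: 12 2-[4-(benzyloxy)phenyl]-3-{5-[5,7-bis(benzyloxy)-4-oxo-4H-chromen-2-yl]-2-methoxyphenyl}-5,7-dimethoxy-4H-chromen-4-one, via hydroxyaryl 1,3-diketone 11 (not isolated)
Conditions: [Cp*RhCl2]2 (2.5 mol%), AgSbF6 (10 mol%), CsOAc (25 mol%), 1,2-dichloroethane, 60 °C, slow addition of 9; then TsOH·H2O (20 mol%), 80 °C
Reagents that add atoms: none
Why: The phenoxide of 10 binds the cationic Cp*Rh fragment (trivalent rhodium) and directs acetate-assisted cleavage of the aldehyde C–H bond to a five-membered acyl rhodacycle; 9 then coordinates, loses N2 to give a rhodium carbene, and 1,1-migratory insertion of the acyl group into the carbene forms the C3–C4 bond, protonation releasing the 2-aryl-1,3-diketone 11 and the trivalent rhodium species without an external oxidant. The closest known reaction type is the Cp*Rh-catalysed aldehyde C–H activation and annulation of salicylaldehydes with α-diazo-1,3-dicarbonyl compounds or sulfoxonium ylides, which gives chromones and flavones by the same acyl–carbene coupling and cyclodehydration. Ring C is then closed by 6-exo-trig addition of the phenolic OH to the ketone carbonyl that carries ring B, followed by acid-catalysed loss of water (TsOH) to the aromatic pyranone. No stereocentre remains, since the CH stereocentre of 11 is lost on dehydration. The step needs control over which aryl group sits on C2 and which on C3, and the connectivity of 9 fixes this: the carbene carbon carries ring E and can only become C3, while the carbonyl carbon carries ring B and is the only ketone the phenol can reach through a six-membered ring. It also needs the acyl–carbene coupling to outrun carbene dimerisation, O–H insertion and insertion into the neighbouring OCH3 group; this is favoured because the carbene is generated on the metal that already holds the acyl ligand and 9 is added slowly. Because the C4 carbon is reached by chelation-assisted C–H metalation and not by attack on a di-ortho-substituted acyl derivative, the crowding between O1 and the C5 methoxy group should not block the bond-forming event.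

Step 7
Reactants: 12 2-[4-(benzyloxy)phenyl]-3-{5-[5,7-bis(benzyloxy)-4-oxo-4H-chromen-2-yl]-2-methoxyphenyl}-5,7-dimethoxy-4H-chromen-4-one
Product: 14 3-[5-(5,7-dihydroxy-4-oxo-4H-chromen-2-yl)-2-methoxyphenyl]-5-hydroxy-2-(4-hydroxyphenyl)-7-methoxy-4H-chromen-4-one, via tetraphenol 5-methyl ether 13 (not isolated)
Conditions: BCl3 (10 equiv), pentamethylbenzene (10 equiv), CH2Cl2, −78 °C to rt; then MeOH, aqueous work-up
Reagents that add atoms: none
Why: Lewis-acid ether cleavage: BCl3 removes the three benzyl groups at low temperature, pentamethylbenzene trapping the benzyl cations before they can alkylate rings A and D, which gives 13; on warming, BCl3 held in a six-membered chelate between C4=O of ring C and the peri C5 methoxy oxygen should cleave that methyl ether alone. The methyl ethers at C7 of ring A and C4' of ring E have no carbonyl oxygen placed to chelate and should stay.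

## Compound list

1 | 1-(2,4,6-trihydroxyphenyl)ethan-1-one | CC(=O)c1c(O)cc(O)cc1O | starting material
2 | 1-[2,4-bis(benzyloxy)-6-hydroxyphenyl]ethan-1-one | CC(=O)c1c(O)cc(OCc2ccccc2)cc1OCc1ccccc1 | intermediate
3 | 3-bromo-4-methoxybenzaldehyde | COc1ccc(C=O)cc1Br | starting material
4 | (E)-1-[2,4-bis(benzyloxy)-6-hydroxyphenyl]-3-(3-bromo-4-methoxyphenyl)prop-2-en-1-one | COc1ccc(/C=C/C(=O)c2c(O)cc(OCc3ccccc3)cc2OCc2ccccc2)cc1Br | intermediate
5 | 5,7-bis(benzyloxy)-2-(3-bromo-4-methoxyphenyl)chroman-4-one (racemic) | COc1ccc(C2CC(=O)c3c(OCc4ccccc4)cc(OCc4ccccc4)cc3O2)cc1Br | intermediate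
6 | 5,7-bis(benzyloxy)-2-(3-bromo-4-methoxyphenyl)-4H-chromen-4-one | COc1ccc(-c2cc(=O)c3c(OCc4ccccc4)cc(OCc4ccccc4)cc3o2)cc1Br | intermediate
7 | 1-[4-(benzyloxy)phenyl]ethan-1-one | CC(=O)c1ccc(OCc2ccccc2)cc1 | starting material
8 | 1-[4-(benzyloxy)phenyl]-2-{5-[5,7-bis(benzyloxy)-4-oxo-4H-chromen-2-yl]-2-methoxyphenyl}ethan-1-one | COc1ccc(-c2cc(=O)c3c(OCc4ccccc4)cc(OCc4ccccc4)cc3o2)cc1CC(=O)c1ccc(OCc2ccccc2)cc1 | intermediate
9 | 1-[4-(benzyloxy)phenyl]-2-{5-[5,7-bis(benzyloxy)-4-oxo-4H-chromen-2-yl]-2-methoxyphenyl}-2-diazoethan-1-one | COc1ccc(-c2cc(=O)c3c(OCc4ccccc4)cc(OCc4ccccc4)cc3o2)cc1C(=[N+]=[N-])C(=O)c1ccc(OCc2ccccc2)cc1 | intermediate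
10 | 2-hydroxy-4,6-dimethoxybenzaldehyde | COc1cc(O)c(C=O)c(OC)c1 | starting material
11 | 1-[4-(benzyloxy)phenyl]-2-{5-[5,7-bis(benzyloxy)-4-oxo-4H-chromen-2-yl]-2-methoxyphenyl}-3-(2-hydroxy-4,6-dimethoxyphenyl)propane-1,3-dione (racemic) | COc1ccc(-c2cc(=O)c3c(OCc4ccccc4)cc(OCc4ccccc4)cc3o2)cc1C(C(=O)c1ccc(OCc2ccccc2)cc1)C(=O)c1c(O)cc(OC)cc1OC | intermediate
12 | 2-[4-(benzyloxy)phenyl]-3-{5-[5,7-bis(benzyloxy)-4-oxo-4H-chromen-2-yl]-2-methoxyphenyl}-5,7-dimethoxy-4H-chromen-4-one | COc1cc(OC)c2c(=O)c(-c3cc(-c4cc(=O)c5c(OCc6ccccc6)cc(OCc6ccccc6)cc5o4)ccc3OC)c(-c3ccc(OCc4ccccc4)cc3)oc2c1 | intermediate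
13 | 3-[5-(5,7-dihydroxy-4-oxo-4H-chromen-2-yl)-2-methoxyphenyl]-2-(4-hydroxyphenyl)-5,7-dimethoxy-4H-chromen-4-one | COc1cc(OC)c2c(=O)c(-c3cc(-c4cc(=O)c5c(O)cc(O)cc5o4)ccc3OC)c(-c3ccc(O)cc3)oc2c1 | intermediate
14 | 3-[5-(5,7-dihydroxy-4-oxo-4H-chromen-2-yl)-2-methoxyphenyl]-5-hydroxy-2-(4-hydroxyphenyl)-7-methoxy-4H-chromen-4-one | COc1cc(O)c2c(=O)c(-c3cc(-c4cc(=O)c5c(O)cc(O)cc5o4)ccc3OC)c(-c3ccc(O)cc3)oc2c1 | target

## Step count and least certain steps

Total step count: 7. Longest linear sequence: 7 steps (1 to 14); 3, 7 and 10 enter as commercial partners.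

Step 6 (key step). The acyl–carbene coupling may be too slow at the crowded rhodium centre, which holds a di-ortho-substituted acyl group and meets a carbene with an ortho-substituted aryl group. The carbene would then be lost by dimerisation, by insertion into the neighbouring OCH3 group or into the phenol O–H bond, and the acyl rhodacycle by decarbonylation. The fallback sets out from 6 and forms the inter-unit bond by cross-coupling. Miyaura borylation of 6 (B2pin2, KOAc, PdCl2(dppf), dioxane, 90 °C) gives 5,7-bis(benzyloxy)-2-[4-methoxy-3-(4,4,5,5-tetramethyl-1,3,2-dioxaborolan-2-yl)phenyl]-4H-chromen-4-one F1. Separately, commercial 2,4,6-trimethoxybenzoyl chloride and 1-(benzyloxy)-4-ethynylbenzene are joined by acyl Sonogashira coupling (PdCl2(PPh3)2, CuI, Et3N, THF, rt) to 3-[4-(benzyloxy)phenyl]-1-(2,4,6-trimethoxyphenyl)prop-2-yn-1-one F2. ICl (CH2Cl2, −78 °C) then brings about the known demethylative 6-endo iodocyclisation to 2-[4-(benzyloxy)phenyl]-3-iodo-5,7-dimethoxy-4H-chromen-4-one F3. Suzuki–Miyaura coupling of F1 with F3 (Pd(OAc)2, SPhos, K3PO4, toluene/H2O, 90 °C) comes back to the route at 12.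

Step 4. Oxidative addition into the C–Br bond next to the methoxy group may be slow, so that self-condensation of the enolate of 7, a second arylation, or enolate addition to C2 of ring F compete. The fallback sets out from 6 and builds the ketone by hydration instead of enolate coupling. Sonogashira coupling of 6 with commercial 1-(benzyloxy)-4-ethynylbenzene (PdCl2(PPh3)2, CuI, Et3N, DMF, 70 °C) gives 5,7-bis(benzyloxy)-2-(3-{[4-(benzyloxy)phenyl]ethynyl}-4-methoxyphenyl)-4H-chromen-4-one F4. Gold-catalysed hydration ((Ph3P)AuCl and AgSbF6, dioxane/H2O, 80 °C) should place the carbonyl on the alkyne carbon attached to ring B, whose para benzyloxy group best stabilises positive charge, and so comes back to the route at 8.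

Step 5. Deprotonation of the hindered CH2 group may be incomplete, so that diazo transfer is slow and the diazo product couples with remaining enolate or decomposes under the base. The fallback sets out from 8 and closes ring C in the ionic sense. Soft enolisation of 8 (MgBr2·OEt2, i-Pr2NEt, CH2Cl2) and C-acylation with commercial 2,4,6-trimethoxybenzoyl chloride gives 1-[4-(benzyloxy)phenyl]-2-{5-[5,7-bis(benzyloxy)-4-oxo-4H-chromen-2-yl]-2-methoxyphenyl}-3-(2,4,6-trimethoxyphenyl)propane-1,3-dione F5. BCl3 and pentamethylbenzene (CH2Cl2, −78 °C to 0 °C) remove the three benzyl groups and one carbonyl-chelated ortho methyl ether, giving 2-[5-(5,7-dihydroxy-4-oxo-4H-chromen-2-yl)-2-methoxyphenyl]-1-(2-hydroxy-4,6-dimethoxyphenyl)-3-(4-hydroxyphenyl)propane-1,3-dione F6. F6 cyclodehydrates in acidic methanol (HCl, MeOH, 60 °C) and comes back to the route at 13, which is taken to 14 with BCl3 at rt as in step 7.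

Step 7. Selectivity in the ether cleavage may be lost: incomplete demethylation at the crowded C5 position of ring A, cleavage of a further methyl ether on long exposure, or C-benzylation of rings A and D by benzyl cations. The fallback moves the demethylation to the simple aldehyde, so that only benzyl groups remain at the end. It sets out from 10: BCl3 (CH2Cl2, 0 °C) cleaves the methyl ether ortho to the formyl group by chelation and gives 2,6-dihydroxy-4-methoxybenzaldehyde F7. F7 and 9 under the conditions of step 6 give 1-[4-(benzyloxy)phenyl]-2-{5-[5,7-bis(benzyloxy)-4-oxo-4H-chromen-2-yl]-2-methoxyphenyl}-3-(2,6-dihydroxy-4-methoxyphenyl)propane-1,3-dione F8, either of whose two equivalent hydroxyl groups closes ring C to 2-[4-(benzyloxy)phenyl]-3-{5-[5,7-bis(benzyloxy)-4-oxo-4H-chromen-2-yl]-2-methoxyphenyl}-5-hydroxy-7-methoxy-4H-chromen-4-one F9. Debenzylation alone (BCl3, pentamethylbenzene, CH2Cl2, −78 °C) comes back to the route at 14.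

## Further compounds

F1 | step 6 | 5,7-bis(benzyloxy)-2-[4-methoxy-3-(4,4,5,5-tetramethyl-1,3,2-dioxaborolan-2-yl)phenyl]-4H-chromen-4-one | COc1ccc(-c2cc(=O)c3c(OCc4ccccc4)cc(OCc4ccccc4)cc3o2)cc1B1OC(C)(C)C(C)(C)O1
F2 | step 6 | 3-[4-(benzyloxy)phenyl]-1-(2,4,6-trimethoxyphenyl)prop-2-yn-1-one | COc1cc(OC)c(C(=O)C#Cc2ccc(OCc3ccccc3)cc2)c(OC)c1
F3 | step 6 | 2-[4-(benzyloxy)phenyl]-3-iodo-5,7-dimethoxy-4H-chromen-4-one | COc1cc(OC)c2c(=O)c(I)c(-c3ccc(OCc4ccccc4)cc3)oc2c1
F4 | step 4 | 5,7-bis(benzyloxy)-2-(3-{[4-(benzyloxy)phenyl]ethynyl}-4-methoxyphenyl)-4H-chromen-4-one | COc1ccc(-c2cc(=O)c3c(OCc4ccccc4)cc(OCc4ccccc4)cc3o2)cc1C#Cc1ccc(OCc2ccccc2)cc1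
F5 | step 5 | 1-[4-(benzyloxy)phenyl]-2-{5-[5,7-bis(benzyloxy)-4-oxo-4H-chromen-2-yl]-2-methoxyphenyl}-3-(2,4,6-trimethoxyphenyl)propane-1,3-dione | COc1ccc(-c2cc(=O)c3c(OCc4ccccc4)cc(OCc4ccccc4)cc3o2)cc1C(C(=O)c1ccc(OCc2ccccc2)cc1)C(=O)c1c(OC)cc(OC)cc1OC
F6 | step 5 | 2-[5-(5,7-dihydroxy-4-oxo-4H-chromen-2-yl)-2-methoxyphenyl]-1-(2-hydroxy-4,6-dimethoxyphenyl)-3-(4-hydroxyphenyl)propane-1,3-dione | COc1ccc(-c2cc(=O)c3c(O)cc(O)cc3o2)cc1C(C(=O)c1ccc(O)cc1)C(=O)c1c(O)cc(OC)cc1OC
F7 | step 7 | 2,6-dihydroxy-4-methoxybenzaldehyde | COc1cc(O)c(C=O)c(O)c1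
F8 | step 7 | 1-[4-(benzyloxy)phenyl]-2-{5-[5,7-bis(benzyloxy)-4-oxo-4H-chromen-2-yl]-2-methoxyphenyl}-3-(2,6-dihydroxy-4-methoxyphenyl)propane-1,3-dione | COc1ccc(-c2cc(=O)c3c(OCc4ccccc4)cc(OCc4ccccc4)cc3o2)cc1C(C(=O)c1ccc(OCc2ccccc2)cc1)C(=O)c1c(O)cc(OC)cc1O
F9 | step 7 | 2-[4-(benzyloxy)phenyl]-3-{5-[5,7-bis(benzyloxy)-4-oxo-4H-chromen-2-yl]-2-methoxyphenyl}-5-hydroxy-7-methoxy-4H-chromen-4-one | COc1cc(O)c2c(=O)c(-c3cc(-c4cc(=O)c5c(OCc6ccccc6)cc(OCc6ccccc6)cc5o4)ccc3OC)c(-c3ccc(OCc4ccccc4)cc3)oc2c1
A1 | alternative 1 | 2-[4-(benzyloxy)phenyl]-3-iodo-5,7-dimethoxy-4H-chromen-4-one | COc1cc(OC)c2c(=O)c(I)c(-c3ccc(OCc4ccccc4)cc3)oc2c1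
A2 | alternative 1 | 5,7-bis(benzyloxy)-2-[4-methoxy-3-(4,4,5,5-tetramethyl-1,3,2-dioxaborolan-2-yl)phenyl]-4H-chromen-4-one | COc1ccc(-c2cc(=O)c3c(OCc4ccccc4)cc(OCc4ccccc4)cc3o2)cc1B1OC(C)(C)C(C)(C)O1
A3 | alternative 2 | 5,7-bis(benzyloxy)-2-(3-{[4-(benzyloxy)phenyl]ethynyl}-4-methoxyphenyl)-4H-chromen-4-one | COc1ccc(-c2cc(=O)c3c(OCc4ccccc4)cc(OCc4ccccc4)cc3o2)cc1C#Cc1ccc(OCc2ccccc2)cc1
A4 | alternative 2 | 3-[4-(benzyloxy)phenyl]-2-{5-[5,7-bis(benzyloxy)-4-oxo-4H-chromen-2-yl]-2-methoxyphenyl}-5,7-dimethoxy-4H-chromen-4-one | COc1cc(OC)c2c(=O)c(-c3ccc(OCc4ccccc4)cc3)c(-c3cc(-c4cc(=O)c5c(OCc6ccccc6)cc(OCc6ccccc6)cc5o4)ccc3OC)oc2c1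
A5 | alternative 3 | 1-[4-(benzyloxy)phenyl]-2-{5-[5,7-bis(benzyloxy)-4-oxo-4H-chromen-2-yl]-2-methoxyphenyl}-3-(2,4,6-trimethoxyphenyl)propane-1,3-dione | COc1ccc(-c2cc(=O)c3c(OCc4ccccc4)cc(OCc4ccccc4)cc3o2)cc1C(C(=O)c1ccc(OCc2ccccc2)cc1)C(=O)c1c(OC)cc(OC)cc1OC
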